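**Retrosynthetic overview**
1. The trimer is ring A–CH2–ring B–CH2–ring C. Both methylene bridges are cut back to three monomers and two formaldehyde-level carbons, joined through quinone-methide-type acceptors as the plant is thought to do.
2. Ring B and ring C come from one monomer, butyrylphloroglucinol. Its benzene ring is closed by the polyketide-synthase-type C6→C1 Claisen cyclisation of a linear 3,5,7-trioxodecanoate unmasked from a pyranone; ring C is its 4-O-methyl ether.
3. Ring A (butyrylfilicinic acid) is not made by methylating an arene. The same tetraketide Claisen closure is run on a chain that already carries the gem-dimethyl carbon, built in the same flask from a β-diketone dianion and dimethyl dimethylmalonate.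
4. Ring order: ring A carbocycle, then the ring B/ring C carbocycle (one batch serves both). After that come only O-methylation, the A–B bridge and last the AB–C bridge; no ring is formed later.

Assumption: the target has no stereogenic centre (the ring A C(CH3)2 carbon carries two identical methyls), so it is achiral and needs no stereocontrol; all compounds are written in the enol tautomer of the given SMILES.

**Route**

Step 1
Reactants: 1 heptane-2,4-dione; 2 dimethyl 2,2-dimethylpropanedioate (dimethyl dimethylmalonate)
Product: 4 butyrylfilicinic acid (2-butanoyl-3,5-dihydroxy-4,4-dimethylcyclohexa-2,5-dien-1-one), via methyl 2,2-dimethyl-3,5,7-trioxodecanoate 3 (not isolated)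
Conditions: LiN(iPr)2 (3.1 equiv), THF, −78 → 0 °C; 2 (1.2 equiv), −78 °C → rt; then Mg(OMe)2 (3 equiv), MeOH, reflux; 1 M HCl
Reagents that add atoms: none
Why: Proposed new method: the kinetic 1,3-dianion of 1 (formed at the CH3 terminus) is C-acylated by the non-enolisable diester 2 to the tetraketide ester 3, whose magnesium-chelated C6 then attacks the C1 ester in a 6-exo Claisen (Dieckmann) closure that is the only cyclisation open to it because the quaternary C2 cannot serve as an aldol donor, is helped by the gem-dimethyl effect and is driven by formation of the very stable β-triketone enolate; the closest known reactions are Harris-type terminal acylation of β-diketone dianions with esters and the Mg(OMe)2-induced Claisen cyclisation of 3,5,7-triketo esters to acylphloroglucinols (the laboratory copy of the polyketide synthase ring closure); no stereocentre is formed.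

Step 2
Reactants: 5 4-hydroxy-6-methyl-2H-pyran-2-one (triacetic acid lactone); 6 methyl butanoate
Product: 9 1-(2,4,6-trihydroxyphenyl)butan-1-one (butyrylphloroglucinol), via 4-hydroxy-6-(2-oxopentyl)-2H-pyran-2-one 7 (not isolated), via methyl 3,5,7-trioxodecanoate 8 (not isolated)
Conditions: 5 (2.2 equiv), LiN(iPr)2 (4.4 equiv), THF/DMPU, −78 → −20 °C; 6 (1.0 equiv), −78 → 0 °C; then MeOH, Mg(OMe)2 (5 equiv), reflux, 16 h; 2 M HCl
Reagents that add atoms: none
Why: Harris-type acylation of the triacetic acid lactone dianion at the 6-methyl carbon gives the masked tetraketide 7, which Mg(OMe)2 opens to the chelated triketo ester 8 and steers into the C6→C1 Claisen cyclisation (rather than the C2→C7 aldol) with aromatisation by enolisation, the same ring closure a polyketide synthase performs on a butyryl starter plus three malonyl units; no stereocentre is formed.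

Step 3
Reactants: 9 1-(2,4,6-trihydroxyphenyl)butan-1-one
Product: 10 1-(2,6-dihydroxy-4-methoxyphenyl)butan-1-one (desaspidinol B)
Conditions: Me2SO4 (1.0 equiv), K2CO3 (1.0 equiv), acetone, 0 °C → rt
Reagents that add atoms: dimethyl sulfate, COS(=O)(=O)OC
Why: Williamson O-methylation with one equivalent of weak base is selective for the 4-OH, the most acidic phenol (para to the ketone) and the only one not hydrogen-bonded to the carbonyl, mirroring the late O-methyl transfer of the biosynthesis; no stereocentre is formed.

Step 4
Reactants: 4 butyrylfilicinic acid; 9 1-(2,4,6-trihydroxyphenyl)butan-1-one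
Product: 13 norflavaspidic acid BB (ring A–CH2–ring B dimer), via 6-(dimethylaminomethyl)butyrylfilicinic acid 11 (not isolated), via 6-methylidene trione 12 (not isolated)
Conditions: 4, (CH3)2N=CH2+ I− (1.05 equiv), MeCN, 0 °C → rt, 1 h; then 9 (3 equiv), NaOAc (1.2 equiv), 50 °C
Reagents that add atoms: N,N-dimethylmethyleneiminium iodide (Eschenmoser's salt), C=[N+](C)C.[I-]
Why: Mannich reaction at the single free enolic ring carbon of 4 followed by E1cB loss of dimethylamine gives the methylidene trione 12, a quinone-methide-type Michael acceptor that the excess phloroglucinol 9 captures by Friedel–Crafts-type C-alkylation and re-aromatisation, the excess of 9 suppressing double alkylation; no stereocentre is formed.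

Step 5
Reactants: 13 norflavaspidic acid BB; 10 1-(2,6-dihydroxy-4-methoxyphenyl)butan-1-one
Product: 16 target trimer (trisdesaspidin BBB), via ring B Mannich base 14 (not isolated), via ring B ortho-quinone methide 15 (not isolated)
Conditions: 13, (CH3)2N=CH2+ I− (1.05 equiv), MeCN, 0 °C → rt; then 10 (4 equiv), NaOAc (1.2 equiv), 60 °C
Reagents that add atoms: N,N-dimethylmethyleneiminium iodide (Eschenmoser's salt), C=[N+](C)C.[I-]
Why: the only nucleophilic CH left in 13 (ring B, flanked by two OH groups) undergoes phenol Mannich aminomethylation, and thermal loss of dimethylamine gives the ortho-quinone methide 15, which is trapped in a Michael/Friedel–Crafts alkylation by the excess of 10 at one of its two equivalent ring positions; no stereocentre is formed and the product is achiral.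

**Compound list**
1 | heptane-2,4-dione | CCCC(=O)CC(C)=O | starting material
2 | dimethyl 2,2-dimethylpropanedioate | COC(=O)C(C)(C)C(=O)OC | starting material
3 | methyl 2,2-dimethyl-3,5,7-trioxodecanoate | CCCC(=O)CC(=O)CC(=O)C(C)(C)C(=O)OC | intermediate
4 | butyrylfilicinic acid, 2-butanoyl-3,5-dihydroxy-4,4-dimethylcyclohexa-2,5-dien-1-one | CCCC(=O)C1=C(O)C(C)(C)C(O)=CC1=O | intermediate
5 | 4-hydroxy-6-methyl-2H-pyran-2-one (triacetic acid lactone) | CC1=CC(O)=CC(=O)O1 | starting material
6 | methyl butanoate | CCCC(=O)OC | starting material
7 | 4-hydroxy-6-(2-oxopentyl)-2H-pyran-2-one | CCCC(=O)CC1=CC(O)=CC(=O)O1 | intermediate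
8 | methyl 3,5,7-trioxodecanoate | CCCC(=O)CC(=O)CC(=O)CC(=O)OC | intermediate
9 | 1-(2,4,6-trihydroxyphenyl)butan-1-one (butyrylphloroglucinol) | CCCC(=O)c1c(O)cc(O)cc1O | intermediate
10 | 1-(2,6-dihydroxy-4-methoxyphenyl)butan-1-one (desaspidinol B) | CCCC(=O)c1c(O)cc(OC)cc1O | intermediate
11 | 2-butanoyl-6-[(dimethylamino)methyl]-3,5-dihydroxy-4,4-dimethylcyclohexa-2,5-dien-1-one | CCCC(=O)C1=C(O)C(C)(C)C(O)=C(CN(C)C)C1=O | intermediate
12 | 2-butanoyl-3-hydroxy-4,4-dimethyl-6-methylidenecyclohex-2-ene-1,5-dione | CCCC(=O)C1=C(O)C(C)(C)C(=O)C(=C)C1=O | intermediate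
13 | norflavaspidic acid BB, 2-butanoyl-6-[(3-butanoyl-2,4,6-trihydroxyphenyl)methyl]-3,5-dihydroxy-4,4-dimethylcyclohexa-2,5-dien-1-one | CCCC(=O)C1=C(O)C(C)(C)C(O)=C(Cc2c(O)cc(O)c(C(=O)CCC)c2O)C1=O | intermediate
14 | ring B Mannich base of 13, carrying CH2N(CH3)2 on the free ring B carbon | CCCC(=O)C1=C(O)C(C)(C)C(O)=C(Cc2c(O)c(CN(C)C)c(O)c(C(=O)CCC)c2O)C1=O | intermediate
15 | ring B ortho-quinone methide from 14 (exocyclic CH2= next to a ring C=O) | CCCC(=O)C1=C(O)C(C)(C)C(O)=C(CC2=C(O)C(=C)C(=O)C(C(=O)CCC)=C2O)C1=O | intermediate
16 | 2-butanoyl-6-[[3-butanoyl-5-[(3-butanoyl-2,4-dihydroxy-6-methoxyphenyl)methyl]-2,4,6-trihydroxyphenyl]methyl]-3,5-dihydroxy-4,4-dimethylcyclohexa-2,5-dien-1-one (trisdesaspidin BBB) | CCCC(=O)C1=C(O)C(C)(C)C(O)=C(Cc2c(O)c(Cc3c(OC)cc(O)c(C(=O)CCC)c3O)c(O)c(C(=O)CCC)c2O)C1=O | target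

**Step count and risks**
Total steps: 5. Longest linear sequence: 3 steps (1 → 4 → 5; equally 2 → 4 → 5 and 2 → 3 → 5).

The three steps most likely to fail:

Step 1 (one-flask dianion acylation and Claisen closure to ring A). The risks are dianion formation at the propyl-side CH2, double attack on the diester, or a sluggish closure onto the hindered ester. The fallback sets out from 9 and comes back at 4. Compound 9 is C-methylated twice at one ring carbon with MeI (2.2 equiv) and NaOMe in MeOH at 0 °C → rt. It passes through 1-(2,4,6-trihydroxy-3-methylphenyl)butan-1-one F1, whose second methylation at the same carbon dearomatises the ring to 4. Ring A then originates from the Claisen product of step 2 and the methyls arrive after cyclisation. The price is one more linear step and chromatographic removal of 3,5-dimethyl and trimethyl by-products.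

Step 4 (A–B bridge). The risks are capture of 12 by unreacted 4 to give the symmetrical dimer, or double alkylation of 9. The fallback sets out from 4 and comes back at 13, and makes the symmetrical dimer on purpose. Compound 4 (2 equiv) is treated with (CH3)2N=CH2+ I− (1 equiv) and NaOAc, so that 12, formed through 11, is captured by a second molecule of 4 to give crystalline albaspidin BB F2. F2 is then equilibrated with excess 9 in dilute aqueous Na2CO3/dioxane at 40 °C (the "rottlerone change": retro-Michael release of 12 and 4, capture of 12 by 9). This gives 13, with the released 4 recycled.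

Step 5 (AB–C bridge). The risks are retro-Michael scrambling of the first bridge under the warmer phenol-Mannich conditions and further alkylation of ring C. The fallback sets out from 10 and comes back at 16 with the two couplings in reverse order. Compound 10 is aminomethylated with (CH3)2N=CH2+ I− to 1-[3-[(dimethylamino)methyl]-2,6-dihydroxy-4-methoxyphenyl]butan-1-one F3. On warming with excess 9 and NaOAc, F3 loses dimethylamine to the ring C ortho-quinone methide F4, which 9 traps to give the ring B–CH2–ring C dimer F5. F5 is then alkylated by 12, generated from 4 via 11 as in step 4 at ≤ 40 °C, to give 16. Attack should occur at the ring B CH, which lies between two free OH groups and ortho to the acidic para-OH, rather than at the ring C CH next to OCH3. The mild filicinic transfer comes last, so the finished bridge never sees the hotter conditions.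

**Further compounds**
F1 | step 1 | 1-(2,4,6-trihydroxy-3-methylphenyl)butan-1-one | CCCC(=O)c1c(O)cc(O)c(C)c1O
F2 | step 4 | albaspidin BB, 6,6'-methylenebis(2-butanoyl-3,5-dihydroxy-4,4-dimethylcyclohexa-2,5-dien-1-one) | CCCC(=O)C1=C(O)C(C)(C)C(O)=C(CC2=C(O)C(C)(C)C(O)=C(C(=O)CCC)C2=O)C1=O
F3 | step 5 | 1-[3-[(dimethylamino)methyl]-2,6-dihydroxy-4-methoxyphenyl]butan-1-one | CCCC(=O)c1c(O)cc(OC)c(CN(C)C)c1O
F4 | step 5 | 2-butanoyl-3-hydroxy-5-methoxy-6-methylidenecyclohexa-2,4-dien-1-one | CCCC(=O)C1=C(O)C=C(OC)C(=C)C1=O
F5 | step 5 | 1-[3-[(3-butanoyl-2,4,6-trihydroxyphenyl)methyl]-2,6-dihydroxy-4-methoxyphenyl]butan-1-one | CCCC(=O)c1c(O)cc(O)c(Cc2c(OC)cc(O)c(C(=O)CCC)c2O)c1O
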